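**Retrosynthetic overview**

1. Target 17 comes from its pentakis(tert-butyldimethylsilyl) ether 16 by fluoride.
2. Ring B (numbered from the methylene-bearing carbon C1') is cut at C4'–C5' and C6'–C1'. The C5'(CH3)/C6'(OCH3) pair is 1-methoxypropyne 14, and C1'–C4' are C3–C6 of 2-pyrone 11. A (4+2) addition with loss of CO2 closes ring B, the only ring formed.
3. Pyrone 11 comes from persilylation of 10, which is made by ortho-quinone methide benzylation of butanoylated 3-oxoglutaric anhydride 8 with the ring A Mannich base 4.
4. 4 comes from 2,4,6-trihydroxytoluene 1 (Friedel-Crafts with 2, then Mannich); 8 from 3-oxopentanedioic acid 5; 14 from chloroacetal 12.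
5. The strategy rests on the pattern of ring B: its single O-methyl sits on C6', next to the C-methyl carbon C5', and the other four ring carbons (CH2-bearing C, C–O, C–butanoyl, C–O) are the carbon chain of an acylated 3-oxoglutarate.

Key step: step 8

**Remarks on the chemistry**

- Compounds 6, 8 and 10 are tautomeric mixtures; each is drawn in one enol form.
- All isolated compounds are achiral. The only stereocentres are the two bridgeheads of transient 15, formed racemic and then destroyed.
- Pyrone atoms are numbered O1, C2 (lactone carbonyl), C3 to C6.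
- 1-Methoxypropyne is made by the chloroacetal/sodium amide route, because alkoxide isomerisation of methyl propargyl ether rests at methoxyallene.

**Route**

Step 1
Reactants: 1 2,4,6-trihydroxytoluene; 2 pentanoyl chloride
Product: 3 1-(2,4,6-trihydroxy-3-methylphenyl)pentan-1-one
Conditions: AlCl3 (3.5 equiv), PhNO2, rt → 65 °C; aq. HCl
Reagents that add atoms: none
Why: Friedel-Crafts acylation of the phloroglucinol ring, whose two free positions are equivalent so that a single ketone should form, the acyl group then deactivating the ring toward a second acylation.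

Step 2
Reactants: 3 1-(2,4,6-trihydroxy-3-methylphenyl)pentan-1-one
Product: 4 1-[3-[(dimethylamino)methyl]-2,4,6-trihydroxy-5-methylphenyl]pentan-1-one
Conditions: aq. Me2NH and aq. CH2O (premixed), EtOH, 0 °C → rt
Reagents that add atoms: formaldehyde, C=O; dimethylamine, CNC
Why: Mannich reaction at the only free position of the electron-rich acylphloroglucinol, the premixed amine and formaldehyde ensuring that the iminium ion and not a second arene takes the benzylic carbon.

Step 3
Reactants: 5 3-oxopentanedioic acid
Product: 6 3-oxoglutaric anhydride (4-hydroxy-2H-pyran-2,6(3H)-dione)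
Conditions: Ac2O, AcOH, 0–10 °C
Reagents that add atoms: none
Why: cyclodehydration of the 1,5-diacid to the six-membered anhydride by acetic anhydride at low temperature, the established preparation of this anhydride, which crystallises from the mixture before it can decarboxylate.

Step 4
Reactants: 6 3-oxoglutaric anhydride; 7 butanoyl chloride
Product: 8 5-butanoyl-4-hydroxy-2H-pyran-2,6(3H)-dione
Conditions: pyridine (2 equiv), DMAP (cat.), CH2Cl2, 0 °C → rt; cold dil. HCl
Reagents that add atoms: none
Why: C-acylation of a strongly acidic cyclic 1,3-dicarbonyl enol with an acid chloride and pyridine, the reaction type used for acyl Meldrum's acids, in which DMAP moves any enol ester to carbon and the stabilised product enolate resists a second acylation.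

Step 5
Reactants: 4 1-[3-[(dimethylamino)methyl]-2,4,6-trihydroxy-5-methylphenyl]pentan-1-one; 8 5-butanoyl-4-hydroxy-2H-pyran-2,6(3H)-dione
Product: 10 5-butanoyl-4,6-dihydroxy-3-[(2,4,6-trihydroxy-3-methyl-5-pentanoylphenyl)methyl]-2H-pyran-2-one, via ortho-quinone methide 9 (not isolated)
Conditions: 8 (1.2 equiv), dioxane, 50 °C; dry sulfonic acid resin (H+ form), filter; used at once
Reagents that add atoms: none
Why: the Mannich base loses dimethylamine on warming to give ortho-quinone methide 9, to which the unsubstituted ring carbon of the dihydroxypyrone tautomer of 8 adds in a Michael reaction (the known C-benzylation of 4-hydroxy-2-pyrones and related cyclic 1,3-dicarbonyl enols), while the strongly acidic 8 and 10 hold the released amine as its ammonium salt so that it should not open the anhydride.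

Step 6
Reactants: 10 5-butanoyl-4,6-dihydroxy-3-[(2,4,6-trihydroxy-3-methyl-5-pentanoylphenyl)methyl]-2H-pyran-2-one
Product: 11 5-butanoyl-4,6-bis(tert-butyldimethylsilyloxy)-3-[[2,4,6-tris(tert-butyldimethylsilyloxy)-3-methyl-5-pentanoylphenyl]methyl]pyran-2-one
Conditions: TBSOTf (5.5 equiv), 2,6-lutidine (7 equiv), CH2Cl2, −78 → 0 °C; pentane, filter under Ar, high vacuum; used crude
Reagents that add atoms: tert-butyldimethylsilyl trifluoromethanesulfonate, CC(C)(C)[Si](C)(C)OS(=O)(=O)C(F)(F)F
Why: silyl triflate with a hindered pyridine base silylates the three phenols and the two enolic hydroxyls (standard silyl ether and silyl enol ether formation), 2,6-lutidine being too weak to turn the two alkyl ketones into silyl enol ethers, and silicon that first binds at the butanoyl oxygen can reach O4 or O6 by 1,5-shift, which leaves the aromatic 4,6-bis(silyloxy)-2-pyrone with its lactone carbonyl next to the benzylated carbon as the expected product.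

Step 7
Reactants: 12 2-chloro-1,1-dimethoxyethane
Product: 14 1-methoxypropyne, via sodium methoxyacetylide 13 (not isolated)
Conditions: NaNH2 (3.1 equiv), liq. NH3, −33 °C; MeI (1.0 equiv), −40 °C; evaporate NH3, distil
Reagents that add atoms: iodomethane, CI
Why: sodium amide eliminates methanol and hydrogen chloride from the chloroacetal and deprotonates the resulting methoxyacetylene, and the acetylide is C-methylated in liquid ammonia, the established route to 1-alkoxy-1-alkynes.

Step 8
Reactants: 11 5-butanoyl-4,6-bis(tert-butyldimethylsilyloxy)-3-[[2,4,6-tris(tert-butyldimethylsilyloxy)-3-methyl-5-pentanoylphenyl]methyl]pyran-2-one; 14 1-methoxypropyne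
Product: 16 1-[3-[[3-butanoyl-2,4-bis(tert-butyldimethylsilyloxy)-6-methoxy-5-methylphenyl]methyl]-2,4,6-tris(tert-butyldimethylsilyloxy)-5-methylphenyl]pentan-1-one, via bridged lactone 15 (not isolated)
Conditions: 14 (6 equiv), PhMe, sealed tube, 100 °C, Ar
Reagents that add atoms: none
Why: Proposed new method: in pyrone 11 the ring carbon C6 is the beta carbon of the C5 butanoyl enone and the far end of the dienoate that ends in the C2 lactone carbonyl, while C3 is the carbon of the C3=C4 silyl enol ether, so the nucleophilic methyl-bearing carbon of ynol ether 14 should bond to C6 and the methoxy-bearing carbon, which becomes a ketene-oxonium carbon, should be taken up by C3, either as an asynchronous inverse-demand (4+2) cycloaddition or as a conjugate addition followed by collapse of the zwitterion. The closest known reaction type is the inverse-electron-demand Diels-Alder reaction of 3- or 5-acyl and alkoxycarbonyl 2-pyrones with ynamines, ketene acetals and alkynyl ethers followed by loss of CO2, which has not been shown for a 5-acyl-4,6-bis(silyloxy)-2-pyrone, whose two donor oxygens lower the reactivity and are the reason for excess alkyne and heat. Ring B is closed by suprafacial (4+2) addition across C3 and C6 to the 2-oxabicyclo[2.2.2]octadienone 15 (in the stepwise picture a six-membered closure of the dienolate carbon C3 onto the ketene-oxonium carbon), and 15 then loses C2 and O1 as CO2 in a retro-(4+2) reaction driven by aromatisation. The two bridgehead centres of 15 are fixed relative to each other by the bicycle and both become sp2 carbons of the benzene ring, so no stereocenter has to be controlled. The one selectivity needed is regiochemical (methyl carbon to C6, methoxyl carbon to C3) and is secured by the matched polarity of the two partners together with the placement of silicon on O6 rather than on the lactone oxygen O2, a position that 1,5-silyl shifts through the butanoyl oxygen cannot reach. All five hydroxyls are silylated so that the ynol ether is not consumed by O-H addition, and 14 has no hydrogen beta to the ether oxygen and so cannot fragment to a ketene at this temperature.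

Step 9
Reactants: 16 pentakis(tert-butyldimethylsilyl) ether of the target
Product: 17 1-[3-[(3-butanoyl-2,4-dihydroxy-6-methoxy-5-methylphenyl)methyl]-2,4,6-trihydroxy-5-methylphenyl]pentan-1-one
Conditions: TBAF (6 equiv), AcOH (6 equiv), THF, 0 °C → rt
Reagents that add atoms: none
Why: fluoride cleaves the five aryl silyl ethers by forming the strong Si-F bond, acetic acid keeping the medium near neutral so that the air-sensitive polyphenolate is not exposed to base, while the aryl methyl ether and both ketones are inert.

**Compound list**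

1 | 2,4,6-trihydroxytoluene | Cc1c(O)cc(O)cc1O | starting material
2 | pentanoyl chloride | CCCCC(Cl)=O | starting material
3 | 1-(2,4,6-trihydroxy-3-methylphenyl)pentan-1-one | CCCCC(=O)c1c(O)cc(O)c(C)c1O | intermediate
4 | 1-[3-[(dimethylamino)methyl]-2,4,6-trihydroxy-5-methylphenyl]pentan-1-one | CCCCC(=O)c1c(O)c(CN(C)C)c(O)c(C)c1O | intermediate
5 | 3-oxopentanedioic acid | OC(=O)CC(=O)CC(=O)O | starting material
6 | 3-oxoglutaric anhydride, drawn as 4-hydroxy-2H-pyran-2,6(3H)-dione | O=C1CC(O)=CC(=O)O1 | intermediate
7 | butanoyl chloride | CCCC(Cl)=O | starting material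
8 | 5-butanoyl-4-hydroxy-2H-pyran-2,6(3H)-dione | CCCC(=O)C1=C(O)CC(=O)OC1=O | intermediate
9 | 3,5-dihydroxy-2-methyl-6-methylidene-4-pentanoylcyclohexa-2,4-dien-1-one (ortho-quinone methide, not isolated) | CCCCC(=O)C1=C(O)C(=C)C(=O)C(C)=C1O | intermediate
10 | 5-butanoyl-4,6-dihydroxy-3-[(2,4,6-trihydroxy-3-methyl-5-pentanoylphenyl)methyl]-2H-pyran-2-one | CCCC(=O)C1=C(O)OC(=O)C(Cc2c(O)c(C)c(O)c(C(=O)CCCC)c2O)=C1O | intermediate
11 | 5-butanoyl-4,6-bis(tert-butyldimethylsilyloxy)-3-[[2,4,6-tris(tert-butyldimethylsilyloxy)-3-methyl-5-pentanoylphenyl]methyl]pyran-2-one | CCCC(=O)C1=C(O[Si](C)(C)C(C)(C)C)OC(=O)C(Cc2c(O[Si](C)(C)C(C)(C)C)c(C)c(O[Si](C)(C)C(C)(C)C)c(C(=O)CCCC)c2O[Si](C)(C)C(C)(C)C)=C1O[Si](C)(C)C(C)(C)C | intermediate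
12 | 2-chloro-1,1-dimethoxyethane | COC(CCl)OC | starting material
13 | sodium methoxyacetylide (not isolated) | [Na+].[C-]#COC | intermediate
14 | 1-methoxypropyne | CC#COC | intermediate
15 | racemic 7-butanoyl-1,8-bis(tert-butyldimethylsilyloxy)-5-methoxy-6-methyl-4-[[2,4,6-tris(tert-butyldimethylsilyloxy)-3-methyl-5-pentanoylphenyl]methyl]-2-oxabicyclo[2.2.2]octa-5,7-dien-3-one (not isolated; one enantiomer drawn) | O=C1O[C@]2(O[Si](C)(C)C(C)(C)C)C(C(=O)CCC)=C(O[Si](C)(C)C(C)(C)C)[C@@]1(Cc3c(O[Si](C)(C)C(C)(C)C)c(C)c(O[Si](C)(C)C(C)(C)C)c(C(=O)CCCC)c3O[Si](C)(C)C(C)(C)C)C(OC)=C2C | intermediate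
16 | 1-[3-[[3-butanoyl-2,4-bis(tert-butyldimethylsilyloxy)-6-methoxy-5-methylphenyl]methyl]-2,4,6-tris(tert-butyldimethylsilyloxy)-5-methylphenyl]pentan-1-one | CCCC(=O)c1c(O[Si](C)(C)C(C)(C)C)c(C)c(OC)c(Cc2c(O[Si](C)(C)C(C)(C)C)c(C)c(O[Si](C)(C)C(C)(C)C)c(C(=O)CCCC)c2O[Si](C)(C)C(C)(C)C)c1O[Si](C)(C)C(C)(C)C | intermediate
17 | 1-[3-[(3-butanoyl-2,4-dihydroxy-6-methoxy-5-methylphenyl)methyl]-2,4,6-trihydroxy-5-methylphenyl]pentan-1-one (CNP0210501.0, achiral) | CCCCC(=O)c1c(O)c(C)c(O)c(Cc2c(O)c(C(=O)CCC)c(O)c(C)c2OC)c1O | target

**Step count and risks**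

Total step count: 9. Longest linear sequence: 6 (steps 1, 2, 5, 6, 8, 9; the ring B branch through steps 3, 4, 5, 6, 8, 9 is equally long).

Steps most likely to fail:

1. Step 8 (proposed new method). The donor-rich pyrone may add the ynol ether too slowly, so that the alkyne oligomerises first. Conjugate addition may also stop without ring closure. If silicon moves to the lactone oxygen, the alkyne would add across the other pair of termini and the butanoyl group would end next to the methoxyl carbon. The fallback uses known chemistry, sets out from 1, 7 and 4, and comes back to the route at 17. Friedel-Crafts acylation of 1 with 7 (AlCl3, PhNO2) should give 1-(2,4,6-trihydroxy-3-methylphenyl)butan-1-one F1. Methylation of the hydroxyl para to the ketone, the only one not hydrogen-bonded to it (Me2SO4, 1 equiv, K2CO3, acetone), should give aspidinol, 1-(2,6-dihydroxy-4-methoxy-3-methylphenyl)butan-1-one F2. Heating F2 with Mannich base 4 (dioxane, 100 °C) releases 9, which should alkylate the one free ring position of F2 and give 17 directly. The price is the selective O-methylation that the main route avoids.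

2. Step 5. The anhydride carbonyl may transfer to the neighbouring hydroxyl of ring A (a six-membered aryl lactone), followed by decarboxylation. The released amine may open the anhydride, or a second benzylation may occur. The fallback silylates ring A before the union; it sets out from 3 and 8 and comes back at 11. Vilsmeier-Haack formylation of 3 (POCl3, DMF; H2O) should give 2,4,6-trihydroxy-3-methyl-5-pentanoylbenzaldehyde F3. Silylation (TBSOTf, 2,6-lutidine, CH2Cl2) should give 2,4,6-tris(tert-butyldimethylsilyloxy)-3-methyl-5-pentanoylbenzaldehyde F4. Knoevenagel condensation of F4 with 8 in the presence of Hantzsch ester (cat. L-proline, CH2Cl2, rt) should give 5-butanoyl-6-hydroxy-3-[[2,4,6-tris(tert-butyldimethylsilyloxy)-3-methyl-5-pentanoylphenyl]methylidene]pyran-2,4-dione F5 (drawn as the Z isomer; the geometry is lost at once). Hydride transfer to F5 in the same flask should give 5-butanoyl-4,6-dihydroxy-3-[[2,4,6-tris(tert-butyldimethylsilyloxy)-3-methyl-5-pentanoylphenyl]methyl]pyran-2-one F6. TBSOTf and 2,6-lutidine on F6 should then give 11.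

3. Step 6. The hydrogen-bonded hydroxyls may be silylated incompletely, silicon may settle on the lactone oxygen instead of O6, or the silyl ketene acetal may hydrolyse while the salt is removed. The fallback uses transient trimethylsilyl protection in the cycloaddition flask, so the diene is never handled; it sets out from 10 and 14 and comes back at 17. Compound 10 is warmed with N,O-bis(trimethylsilyl)acetamide (8 equiv) and 14 in toluene (60 °C, then 100 °C, sealed tube). Under these neutral conditions 5-butanoyl-4,6-bis(trimethylsilyloxy)-3-[[3-methyl-5-pentanoyl-2,4,6-tris(trimethylsilyloxy)phenyl]methyl]pyran-2-one F7 should form and react on in the same flask. It should pass through the racemic trimethylsilyl analogue of the bridged lactone F8 to the pentakis(trimethylsilyl) ether of the target F9. Methanol with a trace of citric acid should then free 17.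

**Further compounds**

F1 | step 8 | 1-(2,4,6-trihydroxy-3-methylphenyl)butan-1-one | CCCC(=O)c1c(O)cc(O)c(C)c1O
F2 | step 8 | aspidinol, 1-(2,6-dihydroxy-4-methoxy-3-methylphenyl)butan-1-one | CCCC(=O)c1c(O)cc(OC)c(C)c1O
F3 | step 5 | 2,4,6-trihydroxy-3-methyl-5-pentanoylbenzaldehyde | CCCCC(=O)c1c(O)c(C=O)c(O)c(C)c1O
F4 | step 5 | 2,4,6-tris(tert-butyldimethylsilyloxy)-3-methyl-5-pentanoylbenzaldehyde | CCCCC(=O)c1c(O[Si](C)(C)C(C)(C)C)c(C=O)c(O[Si](C)(C)C(C)(C)C)c(C)c1O[Si](C)(C)C(C)(C)C
F5 | step 5 | (Z)-5-butanoyl-6-hydroxy-3-[[2,4,6-tris(tert-butyldimethylsilyloxy)-3-methyl-5-pentanoylphenyl]methylidene]pyran-2,4-dione | O=C1OC(O)=C(C(=O)CCC)C(=O)/C1=C/c2c(O[Si](C)(C)C(C)(C)C)c(C)c(O[Si](C)(C)C(C)(C)C)c(C(=O)CCCC)c2O[Si](C)(C)C(C)(C)C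
F6 | step 5 | 5-butanoyl-4,6-dihydroxy-3-[[2,4,6-tris(tert-butyldimethylsilyloxy)-3-methyl-5-pentanoylphenyl]methyl]pyran-2-one | CCCC(=O)C1=C(O)OC(=O)C(Cc2c(O[Si](C)(C)C(C)(C)C)c(C)c(O[Si](C)(C)C(C)(C)C)c(C(=O)CCCC)c2O[Si](C)(C)C(C)(C)C)=C1O
F7 | step 6 | 5-butanoyl-4,6-bis(trimethylsilyloxy)-3-[[3-methyl-5-pentanoyl-2,4,6-tris(trimethylsilyloxy)phenyl]methyl]pyran-2-one | CCCC(=O)C1=C(O[Si](C)(C)C)OC(=O)C(Cc2c(O[Si](C)(C)C)c(C)c(O[Si](C)(C)C)c(C(=O)CCCC)c2O[Si](C)(C)C)=C1O[Si](C)(C)C
F8 | step 6 | racemic 7-butanoyl-5-methoxy-6-methyl-4-[[3-methyl-5-pentanoyl-2,4,6-tris(trimethylsilyloxy)phenyl]methyl]-1,8-bis(trimethylsilyloxy)-2-oxabicyclo[2.2.2]octa-5,7-dien-3-one (one enantiomer drawn) | O=C1O[C@]2(O[Si](C)(C)C)C(C(=O)CCC)=C(O[Si](C)(C)C)[C@@]1(Cc3c(O[Si](C)(C)C)c(C)c(O[Si](C)(C)C)c(C(=O)CCCC)c3O[Si](C)(C)C)C(OC)=C2C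
F9 | step 6 | 1-[3-[[3-butanoyl-6-methoxy-5-methyl-2,4-bis(trimethylsilyloxy)phenyl]methyl]-5-methyl-2,4,6-tris(trimethylsilyloxy)phenyl]pentan-1-one | CCCC(=O)c1c(O[Si](C)(C)C)c(C)c(OC)c(Cc2c(O[Si](C)(C)C)c(C)c(O[Si](C)(C)C)c(C(=O)CCCC)c2O[Si](C)(C)C)c1O[Si](C)(C)C
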